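## Structural features

The target is a stilbenoid trimer made of two trans-2,3-diaryl-2,3-dihydrobenzofurans. The outer one (ring system A) carries a hydroxyl at C4; the inner one (ring system B) carries a hydroxyl at C4 and an (E)-4-hydroxystyryl group at C6. C7 of A is bonded directly to C2 of B, so the benzo ring of A is substituted at four contiguous positions (C3a, C4, C7, C7a). Each heterocycle has two adjacent stereocentres (C2 and C3), both pairs trans and all four R. The two pairs are separated by an aromatic ring and cannot be expected to control each other. C2 of A carries a 2,4-dihydroxyphenyl group and C2 of B carries the ortho,para-dioxygenated benzo ring of A, so both C2–O1 bonds are benzylic ethers that ionise easily under acid, whereas the diarylmethine C3 centres cannot epimerise. Nine free phenols and the stilbene alkene rule out hydrogenolysis, strong oxidants and hot mineral acid late in the route. The real difficulty is absolute control of C3 in each ring, independently, together with the crowded C3–C3a junction of A. The key step uses the pattern at C2 and C3 of A: C3 bears two aryl groups (C3a of the benzo ring and the 3,5-dioxygenated ring), C2 bears one aryl group and oxygen. This is what anti addition of two aryl groups across an (E)-alkenyl boronate leaves once C–B is exchanged for C–O.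

## Logic of the disconnections

36 to 35: the nine aryl O–CH3 bonds are cut last. Methyl ethers are the only phenol protection that survives aryllithiums, palladium catalysis, BCl3 and carbonate base alike. The forward step must cleave nine ethers without opening either benzylic C2–O1 bond or touching the alkene.

35 to 23 and 32: the C2–C3 and O1–C2 bonds of ring system B are cut. This divides the molecule into two halves of similar size, one of them (32) racemic, and removes a ring and two stereocentres at once. The one-carbon partner must bring C2 with reagent-controlled absolute configuration, because the stereocentres of A are too far away to help, and the closure must be trans.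

23 to 20 and 21, and 20 to 19: the benzylic C–S bond and then the O–Si bond are cut. The benzylic carbon on C7 of A is thus carried as a silyl-protected hydroxymethyl group through all organometallic steps. The forward steps must activate a 2,4-dioxygenated benzylic alcohol without acid strong enough to ionise C2–O1.

19 to 18, and 18 to 17: the O1–C2 bond of A is cut, then C2–O is traced back to C2–B. The ring is reduced to an open 1,2,2-triarylethyl chain whose oxygen sits where boron was. The oxidation must be retentive, and the closure must be invertive or pass through the cation, both of which lead to the trans ring from 18.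

17 to 11, 13 and 15 (from 14): the C2–aryl and C3–aryl bonds of A are cut in one operation. Three simple arenes result and the two stereocentres are traced back to an (E)-alkene. The forward step needs metallate shift to outrun direct transmetallation at a β-substituted alkenyl borate. For that reason the boron ligand in 11 is the diol 9 and not pinacol. It also needs facial control by the catalyst at an alkene carrying a di-ortho-substituted aryl group.

11 to 7 and 9, and 7 to 6: the C–B bond and then the alkyne carbon are removed. The alkenyl boronate becomes an aryl aldehyde. Hydroboration must be syn and terminal, and the boron ligand must be exchangeable in the same flask.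

6 to 4 (through 5), and 4 to 1: the ring C–CHO bond is cut between the two oxygens, then the protecting groups are removed in thought (4 to 3 to 2 to 1). Everything is traced to one commercial benzaldehyde. The lithiation must go to the position flanked by both oxygens, which the acetal and methyl ether direct cooperatively.

32 to 31 to 30 to 29: the C–S bond, the carbinol C–H bond and (in reverse) one O–CH3 bond are traced back. The quinone-methide precursor becomes a symmetric 2,6-dimethoxybenzophenone, so no regiochemical question arises. The forward demethylation must stop after one of two equivalent ortho ethers, which carbonyl chelation ensures.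

29 to 26 and 27 (through 28), and 26 to 24 and 25: the aryl–carbonyl bond and the stilbene C=C bond are cut. Four commercial pieces result. The aryllithium must be formed by halogen exchange at low temperature so that the stilbene is not attacked, and the olefination must be (E)-selective.

13 to 12, 15 to 14, and 9 to 8: an O–S bond, a C–Li bond and two C–CH3 bonds are cut; each is a single standard operation on a commercial compound.

## Other disconnections considered

Alternative 1: The cut is made at O1–C2 and C3–H of ring system A, back to the achiral triarylethylene A2, which carries a free para-phenol on the C2 aryl group and a free ortho-phenol on the benzo ring. In the forward direction a chiral BINOL-derived phosphoric acid would protonate the diaryl-substituted alkene carbon, turning the para-hydroxyaryl group into a para-quinone methide, and would then guide the ortho-phenol onto the methide carbon to give A1.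
- In its favour: it is catalytic and atom-economic, needs no stoichiometric organometallic and no boron ligand, and closes the ring in the step that creates both stereocentres. On this last point it is better than the chosen plan, which needs two further steps (10 and 11) to reach the ring.
- Against it: the enantio-determining event is protonation of a carbon flanked by two aryl groups and remote from the phenol that anchors the catalyst. Acids of this class control the carbon attacked by the nucleophile (C2) far better than the protonated carbon (C3). Here C2 is the centre that can equilibrate under the same acid, so the permanent centre C3 would rest on the weaker control element.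
- Structurally, it needs one phenol differentiated from the other eight, and a bromine at C7 that must still be converted into the hydroxymethyl group before the inner ring can be built.
- Comparison: the chosen plan sets C3 directly by the face of the alkene that palladium occupies and ties C2 to it by anti addition. Overall step counts would be similar. The chosen plan is stronger on stereochemical logic, the alternative on economy of the ring-forming event.

Alternative 2: The cut is made at C2–C3 and O1–C2 of ring system B. Base would release an ortho-quinone methide from a sulfone and a benzylic ylide from a sulfonium salt, and their formal [4+1] union would give A3, which is identical with 35.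
- In its favour: it is the most convergent cut available, it forms a ring, two bonds and two stereocentres while joining two halves, and the quinone-methide half is achiral and easy to make. On convergence it is better than the conjunctive coupling.
- It is in fact adopted here as step 19, with 23 and 32 as partners, so on this point the two plans are equal.
- Against it as the defining step: it leaves the harder problem open. Its sulfonium partner already contains ring system A with both stereocentres and the tetrasubstituted benzo ring. Moreover, the stereocentres of A cannot steer the annulation, so a chiral sulfide is needed in any case.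
- Comparison: the two disconnections are complementary and not rivals. The chosen plan supplies the enantioselective construction of A that this one presupposes.

Alternative 3: The cut is made at C3–C3a of ring system B. The flavanone A5 would be treated with PhI(OAc)2 (trivalent iodine) and H2SO4 in trimethyl orthoformate, so that the aryl carbon shifts from the carbonyl carbon to C3 and the six-membered ring contracts to the trans ester A4.
- In its favour: the flavanone comes from an aldol and oxa-Michael sequence between an aldehyde derived from 20 and a simple 2-hydroxyacetophenone; the contraction is reliably trans; and the bromine at C6 allows a late Heck reaction for the stilbene. In simplicity of the fragment coupling it is the equal of the chosen plan.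
- Against it: C3 ends up with an ester, not the 3,5-dioxygenated aryl group. Hydrolysis, activation and a decarboxylative arylation would have to follow, and the radical or organometallic C3 intermediate could only rely on the trans preference of the ring.
- The oxidant and H2SO4 meet the electron-rich arenes and the acid-labile C2–O1 bond of A. The flavanone C2 centre needs its own asymmetric step and can be lost by retro-oxa-Michael opening.
- Comparison: mechanistically it builds the right ring but the wrong substituent, and it costs about four more steps after its key step than the single annulation of step 19. The chosen plan is preferred on step economy and on functional-group tolerance.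

Key step: step 9

Assumption: the antipode of the MandyPhos ligand in step 9 is to be the one that gives the drawn configuration of 17, as judged by analogy with simpler substrates. If the sense of induction is the opposite one, the mirror-image ligand is used and nothing else changes. Sulfide 21 is used in step 13 as the enantiomer that delivers the drawn configuration of 35.

Abbreviation: B(mac) is a boronic ester of cis-1,2-dimethylacenaphthene-1,2-diol (9).

## Route

Step 1
Reactants: 1 2-hydroxy-4-methoxybenzaldehyde
Product: 2 4-methoxy-2-(methoxymethoxy)benzaldehyde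
Conditions: MOMCl, i-Pr2NEt, CH2Cl2, 0 °C → rt
Reagents that add atoms: chloromethyl methyl ether, COCCl
Why: Williamson-type O-alkylation of the phenol; the MOM ether is chosen because it is the strongest ortho-director for step 4 and can leave as an oxocarbenium ion in step 11.

Step 2
Reactants: 2 4-methoxy-2-(methoxymethoxy)benzaldehyde
Product: 3 [4-methoxy-2-(methoxymethoxy)phenyl]methanol
Conditions: NaBH4, MeOH, 0 °C
Reagents that add atoms: none
Why: Borohydride reduction of the aryl aldehyde; the acetal and the methyl ether are inert.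

Step 3
Reactants: 3 [4-methoxy-2-(methoxymethoxy)phenyl]methanol
Product: 4 triisopropyl{[4-methoxy-2-(methoxymethoxy)phenyl]methoxy}silane
Conditions: TIPSCl, imidazole, DMF, rt
Reagents that add atoms: chlorotriisopropylsilane, CC(C)[Si](Cl)(C(C)C)C(C)C
Why: Silylation of the primary alcohol; the bulky TIPS ether resists n-BuLi, aryllithiums, aqueous base and mild acid and is removed by fluoride in step 12.

Step 4
Reactants: 4 triisopropyl{[4-methoxy-2-(methoxymethoxy)phenyl]methoxy}silane
Product: 6 6-methoxy-2-(methoxymethoxy)-3-[(triisopropylsilyloxy)methyl]benzaldehyde, via aryllithium 5 (not isolated)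
Conditions: n-BuLi, THF, 0 °C; then DMF, 0 °C → rt; aq. NH4Cl
Reagents that add atoms: N,N-dimethylformamide, CN(C)C=O
Why: Directed ortho-metalation: the proton between the OMOM and OMe groups is the most acidic because both oxygens coordinate lithium, and the aryllithium is formylated by DMF.

Step 5
Reactants: 6 6-methoxy-2-(methoxymethoxy)-3-[(triisopropylsilyloxy)methyl]benzaldehyde
Product: 7 2-ethynyl-1-methoxy-3-(methoxymethoxy)-4-[(triisopropylsilyloxy)methyl]benzene
Conditions: dimethyl (1-diazo-2-oxopropyl)phosphonate, K2CO3, MeOH, rt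
Reagents that add atoms: dimethyl (1-diazo-2-oxopropyl)phosphonate, COP(=O)(OC)C(=[N+]=[N-])C(C)=O
Why: Ohira–Bestmann (Seyferth–Gilbert) homologation of the aldehyde to the terminal alkyne under carbonate conditions that leave the MOM and TIPS ethers alone.

Step 6
Reactants: 8 acenaphthenequinone
Product: 9 cis-1,2-dimethylacenaphthene-1,2-diol (meso)
Conditions: AlMe3, toluene, 0 °C → rt; aq. potassium sodium tartrate
Reagents that add atoms: trimethylaluminium, C[Al](C)C
Why: Double methyl addition to the 1,2-diketone; the second methyl group should enter anti to the bulky aluminium alkoxide and give the cis diol, and any trans isomer is removed by crystallisation.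

Step 7
Reactants: 7 2-ethynyl-1-methoxy-3-(methoxymethoxy)-4-[(triisopropylsilyloxy)methyl]benzene; 9 cis-1,2-dimethylacenaphthene-1,2-diol
Product: 11 B(mac) ester of (E)-2-{6-methoxy-2-(methoxymethoxy)-3-[(triisopropylsilyloxy)methyl]phenyl}ethenylboronic acid, via alkenyl catechol boronate 10 (not isolated)
Conditions: catecholborane, Cy2BH (10 mol%), THF, rt; then 9, rt
Reagents that add atoms: catecholborane, B1Oc2ccccc2O1
Why: Dicyclohexylborane-catalysed syn hydroboration puts boron on the terminal carbon and gives the (E)-alkenyl catechol boronate, whose labile catechol is displaced by diol 9 (transesterification). The B(mac) ester replaces the usual pinacol ester because β-substituted alkenyl pinacol borates tend to hand the alkenyl group to palladium instead of undergoing the metallate shift.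

Step 8
Reactants: 12 3,5-dimethoxyphenol
Product: 13 3,5-dimethoxyphenyl trifluoromethanesulfonate
Conditions: Tf2O, pyridine, CH2Cl2, 0 °C
Reagents that add atoms: trifluoromethanesulfonic anhydride, O=S(=O)(OS(=O)(=O)C(F)(F)F)C(F)(F)F
Why: O-sulfonylation of the phenol; the triflate is the halide-free electrophile that the conjunctive coupling requires.

Step 9
Reactants: 11 B(mac) ester of (E)-2-{6-methoxy-2-(methoxymethoxy)-3-[(triisopropylsilyloxy)methyl]phenyl}ethenylboronic acid; 13 3,5-dimethoxyphenyl trifluoromethanesulfonate; 14 1-bromo-2,4-dimethoxybenzene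
Product: 17 B(mac) ester of [(1S,2R)-1-(2,4-dimethoxyphenyl)-2-(3,5-dimethoxyphenyl)-2-{6-methoxy-2-(methoxymethoxy)-3-[(triisopropylsilyloxy)methyl]phenyl}ethyl]boronic acid (anti adduct), via 2,4-dimethoxyphenyllithium 15 (not isolated), via lithium borate complex 16 (not isolated)
Conditions: 14, t-BuLi (2 equiv), Et2O, −78 °C; add to 11, THF, −78 °C → rt; then 13, NaOTf, Pd(OAc)2 (2 mol%), MandyPhos ligand (2.4 mol%), THF, 60 °C
Reagents that add atoms: none
Why: Halogen–lithium exchange gives 15, which adds to boron of 11 to form the four-coordinate borate 16; oxidative addition of 13 to zerovalent palladium gives a cationic arylpalladium triflate (divalent palladium) that binds the alkene of 16, triggers 1,2-migration of the 2,4-dimethoxyphenyl group from boron to Cα anti to the metal, and then joins the 3,5-dimethoxyphenyl group to Cβ by reductive elimination. The closest known reaction type is the enantioselective palladium-catalysed conjunctive cross-coupling of β-substituted alkenyl boron ate complexes with aryl triflates. No ring is closed. Cβ (the later C3) is set by the MandyPhos ligand (1,1′-bis[bis(4-methoxy-3,5-dimethylphenyl)phosphino]-2,2′-bis[(dimethylamino)phenylmethyl]ferrocene), which selects the alkene face that palladium occupies. Cα (the later C2) follows from Cβ because migration is anti to palladium and reductive elimination is retentive, so the (E)-alkene can give only the anti (1S,2R) adduct. The step needs metallate shift to win over direct transmetallation (Suzuki–Miyaura coupling), which the hindered B(mac) ester secures where a pinacol ester would not. It also needs a halide-free medium, secured by the triflate electrophile and by NaOTf, which removes the bromide left by the exchange. The MOM, TIPS and methyl ethers are inert to the aryllithium at −78 °C and to the catalyst.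

Step 10
Reactants: 17 B(mac) ester of [(1S,2R)-1-(2,4-dimethoxyphenyl)-2-(3,5-dimethoxyphenyl)-2-{6-methoxy-2-(methoxymethoxy)-3-[(triisopropylsilyloxy)methyl]phenyl}ethyl]boronic acid
Product: 18 (1S,2R)-1-(2,4-dimethoxyphenyl)-2-(3,5-dimethoxyphenyl)-2-{6-methoxy-2-(methoxymethoxy)-3-[(triisopropylsilyloxy)methyl]phenyl}ethanol
Conditions: H2O2 (30% aq.), NaOH (3 M), THF, 0 °C → rt
Reagents that add atoms: hydrogen peroxide, OO
Why: Peroxide oxidation of the secondary boronate; carbon migrates from boron to oxygen with retention, so the (1S,2R) carbinol results and diol 9 is released for reuse.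

Step 11
Reactants: 18 (1S,2R)-1-(2,4-dimethoxyphenyl)-2-(3,5-dimethoxyphenyl)-2-{6-methoxy-2-(methoxymethoxy)-3-[(triisopropylsilyloxy)methyl]phenyl}ethanol
Product: 19 (2R,3R)-2-(2,4-dimethoxyphenyl)-3-(3,5-dimethoxyphenyl)-4-methoxy-7-[(triisopropylsilyloxy)methyl]-2,3-dihydrobenzofuran
Conditions: TsOH·H2O (20 mol%), CH2Cl2/MeOH (10:1), 0 °C → rt
Reagents that add atoms: none
Why: Acid ionises the doubly activated benzylic carbinol; the neighbouring MOM-ether oxygen (or the phenol freed from it) captures the cation to close the five-membered ring, and MeOH takes up the methoxymethyl cation. Closure at C2 is reversible under these conditions, so the more stable 2,3-trans isomer should result whatever the carbinol configuration, while C3 is untouched.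

Step 12
Reactants: 19 (2R,3R)-2-(2,4-dimethoxyphenyl)-3-(3,5-dimethoxyphenyl)-4-methoxy-7-[(triisopropylsilyloxy)methyl]-2,3-dihydrobenzofuran
Product: 20 [(2R,3R)-2-(2,4-dimethoxyphenyl)-3-(3,5-dimethoxyphenyl)-4-methoxy-2,3-dihydrobenzofuran-7-yl]methanol
Conditions: TBAF, THF, 0 °C → rt
Reagents that add atoms: none
Why: Fluoride cleavage of the silyl ether; the phenolic oxygen is now part of the ring, so no ortho-quinone methide can form.

Step 13
Reactants: 20 [(2R,3R)-2-(2,4-dimethoxyphenyl)-3-(3,5-dimethoxyphenyl)-4-methoxy-2,3-dihydrobenzofuran-7-yl]methanol; 21 isothiocineole (4,7,7-trimethyl-6-thiabicyclo[3.2.1]octane; enantiomer chosen for the (2R,3R) inner ring of step 19)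
Product: 23 6-{[(2R,3R)-2-(2,4-dimethoxyphenyl)-3-(3,5-dimethoxyphenyl)-4-methoxy-2,3-dihydrobenzofuran-7-yl]methyl}-4,7,7-trimethyl-6-thiabicyclo[3.2.1]octan-6-ium tetrafluoroborate (one epimer at sulfur expected, not assigned), via benzylic mesylate 22 (not isolated)
Conditions: Ms2O, 2,6-di-tert-butyl-4-methylpyridine, 21, CH2Cl2, −40 → 0 °C; then aq. NaBF4
Reagents that add atoms: sodium tetrafluoroborate, [Na+].F[B-](F)(F)F
Why: The electron-rich benzylic alcohol is activated as its mesylate, which alkylates the sulfide on its less hindered lone pair (substitution at a 2,4-dioxygenated benzylic carbon). The hindered pyridine keeps the medium non-acidic so that the C2–O1 bond does not ionise, and anion exchange gives the tetrafluoroborate salt.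

Step 14
Reactants: 24 4-bromo-3,5-dimethoxybenzaldehyde; 25 diethyl (4-methoxybenzyl)phosphonate
Product: 26 2-bromo-1,3-dimethoxy-5-[(E)-2-(4-methoxyphenyl)ethenyl]benzene
Conditions: KOt-Bu, THF, 0 °C → rt
Reagents that add atoms: none
Why: Horner–Wadsworth–Emmons olefination; the benzylic phosphonate anion gives the (E)-stilbene.

Step 15
Reactants: 26 2-bromo-1,3-dimethoxy-5-[(E)-2-(4-methoxyphenyl)ethenyl]benzene; 27 3,5-dimethoxybenzoyl chloride
Product: 29 {2,6-dimethoxy-4-[(E)-2-(4-methoxyphenyl)ethenyl]phenyl}(3,5-dimethoxyphenyl)methanone, via aryllithium 28 (not isolated)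
Conditions: n-BuLi, THF, −78 °C; then cannulate into 27, THF, −78 °C
Reagents that add atoms: none
Why: Bromine–lithium exchange at −78 °C is faster than addition of n-BuLi to the stilbene; inverse addition of the di-ortho-substituted aryllithium to the acid chloride stops at the hindered ketone (nucleophilic acyl substitution).

Step 16
Reactants: 29 {2,6-dimethoxy-4-[(E)-2-(4-methoxyphenyl)ethenyl]phenyl}(3,5-dimethoxyphenyl)methanone
Product: 30 {2-hydroxy-6-methoxy-4-[(E)-2-(4-methoxyphenyl)ethenyl]phenyl}(3,5-dimethoxyphenyl)methanone
Conditions: BCl3 (1.2 equiv), CH2Cl2, −78 → 0 °C; H2O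
Reagents that add atoms: none
Why: Chelation-controlled demethylation: BCl3 binds the carbonyl oxygen and cleaves one of the two equivalent ortho-methoxy groups through a six-membered chelate; the boron chelate then shields the second one, and the remote methyl ethers do not react at this temperature.

Step 17
Reactants: 30 {2-hydroxy-6-methoxy-4-[(E)-2-(4-methoxyphenyl)ethenyl]phenyl}(3,5-dimethoxyphenyl)methanone
Product: 31 2-[(3,5-dimethoxyphenyl)(hydroxy)methyl]-3-methoxy-5-[(E)-2-(4-methoxyphenyl)ethenyl]phenol (racemic)
Conditions: NaBH4, THF/MeOH, 0 °C → rt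
Reagents that add atoms: none
Why: Borohydride reduction of the ortho-hydroxybenzophenone to the benzhydrol; the product is used at once because it is an acid-sensitive quinone-methide precursor.

Step 18
Reactants: 31 2-[(3,5-dimethoxyphenyl)(hydroxy)methyl]-3-methoxy-5-[(E)-2-(4-methoxyphenyl)ethenyl]phenol
Product: 32 2-[(3,5-dimethoxyphenyl)(4-methylbenzenesulfonyl)methyl]-3-methoxy-5-[(E)-2-(4-methoxyphenyl)ethenyl]phenol (racemic)
Conditions: p-TolSO2H, CH2Cl2, rt
Reagents that add atoms: 4-methylbenzenesulfinic acid, Cc1ccc(S(=O)O)cc1
Why: The sulfinic acid ionises the ortho-hydroxybenzhydrol and adds to the resulting quinone methide through sulfur (SN1-type substitution), giving a bench-stable sulfone that releases the quinone methide again under base.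

Step 19
Reactants: 23 the sulfonium tetrafluoroborate of step 13; 32 2-[(3,5-dimethoxyphenyl)(4-methylbenzenesulfonyl)methyl]-3-methoxy-5-[(E)-2-(4-methoxyphenyl)ethenyl]phenol
Product: 35 (2R,3R)-2-[(2R,3R)-2-(2,4-dimethoxyphenyl)-3-(3,5-dimethoxyphenyl)-4-methoxy-2,3-dihydrobenzofuran-7-yl]-3-(3,5-dimethoxyphenyl)-4-methoxy-6-[(E)-2-(4-methoxyphenyl)ethenyl]-2,3-dihydrobenzofuran, via ortho-quinone methide 33 (not isolated), via sulfonium ylide 34 (not isolated)
Conditions: Cs2CO3 (3 equiv), CH2Cl2/MeCN, 0 °C → rt, slow addition of 32
Reagents that add atoms: none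
Why: Formal [4+1] annulation of a sulfonium ylide with an ortho-quinone methide: Cs2CO3 eliminates sulfinate from 32 and deprotonates 23, conjugate addition of the ylide carbon to the methide carbon forms C2–C3 and restores the aromatic ring, and the phenoxide then displaces the sulfide in a 5-exo-tet SN2 closure (O1–C2). C2 is set by the chiral sulfide, which exposes one face of the ylide carbon (inverted in the closure); C3 follows from the preferred anti betaine, which leads to the trans ring.

Step 20
Reactants: 35 the nona-O-methyl ether of step 19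
Product: 36 (2R,3R)-2-[(2R,3R)-2-(2,4-dihydroxyphenyl)-3-(3,5-dihydroxyphenyl)-4-hydroxy-2,3-dihydrobenzofuran-7-yl]-3-(3,5-dihydroxyphenyl)-6-[(E)-2-(4-hydroxyphenyl)ethenyl]-2,3-dihydrobenzofuran-4-ol (CNP0217875.2)
Conditions: BBr3, CH2Cl2, −78 → 0 °C; then MeOH, H2O
Reagents that add atoms: none
Why: Lewis-acid cleavage of the nine aryl methyl ethers by bromide attack on the boron-activated methyl groups; the low temperature is meant to outrun ionisation of the benzylic C2–O1 bonds, and both rings are already in their more stable trans form should these bonds open reversibly.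

## Compound list

1 | 2-hydroxy-4-methoxybenzaldehyde | COc1ccc(C=O)c(O)c1 | starting material
2 | 4-methoxy-2-(methoxymethoxy)benzaldehyde | COCOc1cc(OC)ccc1C=O | intermediate
3 | [4-methoxy-2-(methoxymethoxy)phenyl]methanol | COCOc1cc(OC)ccc1CO | intermediate
4 | triisopropyl{[4-methoxy-2-(methoxymethoxy)phenyl]methoxy}silane | COCOc1cc(OC)ccc1CO[Si](C(C)C)(C(C)C)C(C)C | intermediate
5 | {6-methoxy-2-(methoxymethoxy)-3-[(triisopropylsilyloxy)methyl]phenyl}lithium (not isolated) | [Li]c1c(OC)ccc(CO[Si](C(C)C)(C(C)C)C(C)C)c1OCOC | intermediate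
6 | 6-methoxy-2-(methoxymethoxy)-3-[(triisopropylsilyloxy)methyl]benzaldehyde | COc1ccc(CO[Si](C(C)C)(C(C)C)C(C)C)c(OCOC)c1C=O | intermediate
7 | 2-ethynyl-1-methoxy-3-(methoxymethoxy)-4-[(triisopropylsilyloxy)methyl]benzene | COc1ccc(CO[Si](C(C)C)(C(C)C)C(C)C)c(OCOC)c1C#C | intermediate
8 | acenaphthenequinone | O=C1C(=O)c2cccc3cccc1c23 | starting material
9 | cis-1,2-dimethylacenaphthene-1,2-diol (meso) | C[C@@]1(O)c2cccc3cccc(c23)[C@]1(C)O | intermediate
10 | catechol ester of (E)-2-{6-methoxy-2-(methoxymethoxy)-3-[(triisopropylsilyloxy)methyl]phenyl}ethenylboronic acid (not isolated) | COc1ccc(CO[Si](C(C)C)(C(C)C)C(C)C)c(OCOC)c1/C=C/B1Oc2ccccc2O1 | intermediate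
11 | B(mac) ester of (E)-2-{6-methoxy-2-(methoxymethoxy)-3-[(triisopropylsilyloxy)methyl]phenyl}ethenylboronic acid | COc1ccc(CO[Si](C(C)C)(C(C)C)C(C)C)c(OCOC)c1/C=C/B1O[C@]2(C)c3cccc4cccc(c34)[C@]2(C)O1 | intermediate
12 | 3,5-dimethoxyphenol | COc1cc(O)cc(OC)c1 | starting material
13 | 3,5-dimethoxyphenyl trifluoromethanesulfonate | COc1cc(OC)cc(OS(=O)(=O)C(F)(F)F)c1 | intermediate
14 | 1-bromo-2,4-dimethoxybenzene | COc1ccc(Br)c(OC)c1 | starting material
15 | 2,4-dimethoxyphenyllithium (not isolated) | [Li]c1ccc(OC)cc1OC | intermediate
16 | lithium (E)-alkenyl(2,4-dimethoxyphenyl) B(mac) borate from 11 and 15 (not isolated; configuration at boron immaterial) | [Li+].COc1ccc(CO[Si](C(C)C)(C(C)C)C(C)C)c(OCOC)c1/C=C/[B-]1(c2ccc(OC)cc2OC)O[C@]2(C)c3cccc4cccc(c34)[C@]2(C)O1 | intermediate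
17 | B(mac) ester of [(1S,2R)-1-(2,4-dimethoxyphenyl)-2-(3,5-dimethoxyphenyl)-2-{6-methoxy-2-(methoxymethoxy)-3-[(triisopropylsilyloxy)methyl]phenyl}ethyl]boronic acid | COc1ccc(CO[Si](C(C)C)(C(C)C)C(C)C)c(OCOC)c1[C@@H](c1cc(OC)cc(OC)c1)[C@@H](c1ccc(OC)cc1OC)B1O[C@]2(C)c3cccc4cccc(c34)[C@]2(C)O1 | intermediate
18 | (1S,2R)-1-(2,4-dimethoxyphenyl)-2-(3,5-dimethoxyphenyl)-2-{6-methoxy-2-(methoxymethoxy)-3-[(triisopropylsilyloxy)methyl]phenyl}ethanol | COc1ccc(CO[Si](C(C)C)(C(C)C)C(C)C)c(OCOC)c1[C@@H](c1cc(OC)cc(OC)c1)[C@@H](c1ccc(OC)cc1OC)O | intermediate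
19 | (2R,3R)-2-(2,4-dimethoxyphenyl)-3-(3,5-dimethoxyphenyl)-4-methoxy-7-[(triisopropylsilyloxy)methyl]-2,3-dihydrobenzofuran | CC(C)[Si](OCc1ccc(OC)c2c1O[C@@H](c1ccc(OC)cc1OC)[C@@H]2c1cc(OC)cc(OC)c1)(C(C)C)C(C)C | intermediate
20 | [(2R,3R)-2-(2,4-dimethoxyphenyl)-3-(3,5-dimethoxyphenyl)-4-methoxy-2,3-dihydrobenzofuran-7-yl]methanol | OCc1ccc(OC)c2c1O[C@@H](c1ccc(OC)cc1OC)[C@@H]2c1cc(OC)cc(OC)c1 | intermediate
21 | isothiocineole (4,7,7-trimethyl-6-thiabicyclo[3.2.1]octane; one enantiomer, its stereocentres left unspecified in the SMILES of 21, 23 and 34) | CC1CCC2CC1SC2(C)C | starting material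
22 | [(2R,3R)-2-(2,4-dimethoxyphenyl)-3-(3,5-dimethoxyphenyl)-4-methoxy-2,3-dihydrobenzofuran-7-yl]methyl methanesulfonate (not isolated) | CS(=O)(=O)OCc1ccc(OC)c2c1O[C@@H](c1ccc(OC)cc1OC)[C@@H]2c1cc(OC)cc(OC)c1 | intermediate
23 | 6-{[(2R,3R)-2-(2,4-dimethoxyphenyl)-3-(3,5-dimethoxyphenyl)-4-methoxy-2,3-dihydrobenzofuran-7-yl]methyl}-4,7,7-trimethyl-6-thiabicyclo[3.2.1]octan-6-ium tetrafluoroborate (sulfur configuration not assigned) | CC1CCC2CC1[S+](Cc1ccc(OC)c3c1O[C@@H](c1ccc(OC)cc1OC)[C@@H]3c1cc(OC)cc(OC)c1)C2(C)C.F[B-](F)(F)F | intermediate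
24 | 4-bromo-3,5-dimethoxybenzaldehyde | COc1cc(C=O)cc(OC)c1Br | starting material
25 | diethyl (4-methoxybenzyl)phosphonate | CCOP(=O)(Cc1ccc(OC)cc1)OCC | starting material
26 | 2-bromo-1,3-dimethoxy-5-[(E)-2-(4-methoxyphenyl)ethenyl]benzene | COc1ccc(/C=C/c2cc(OC)c(Br)c(OC)c2)cc1 | intermediate
27 | 3,5-dimethoxybenzoyl chloride | COc1cc(OC)cc(C(Cl)=O)c1 | starting material
28 | {2,6-dimethoxy-4-[(E)-2-(4-methoxyphenyl)ethenyl]phenyl}lithium (not isolated) | [Li]c1c(OC)cc(/C=C/c2ccc(OC)cc2)cc1OC | intermediate
29 | {2,6-dimethoxy-4-[(E)-2-(4-methoxyphenyl)ethenyl]phenyl}(3,5-dimethoxyphenyl)methanone | COc1ccc(/C=C/c2cc(OC)c(C(=O)c3cc(OC)cc(OC)c3)c(OC)c2)cc1 | intermediate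
30 | {2-hydroxy-6-methoxy-4-[(E)-2-(4-methoxyphenyl)ethenyl]phenyl}(3,5-dimethoxyphenyl)methanone | COc1ccc(/C=C/c2cc(O)c(C(=O)c3cc(OC)cc(OC)c3)c(OC)c2)cc1 | intermediate
31 | 2-[(3,5-dimethoxyphenyl)(hydroxy)methyl]-3-methoxy-5-[(E)-2-(4-methoxyphenyl)ethenyl]phenol (racemic) | COc1ccc(/C=C/c2cc(O)c(C(O)c3cc(OC)cc(OC)c3)c(OC)c2)cc1 | intermediate
32 | 2-[(3,5-dimethoxyphenyl)(4-methylbenzenesulfonyl)methyl]-3-methoxy-5-[(E)-2-(4-methoxyphenyl)ethenyl]phenol (racemic) | COc1ccc(/C=C/c2cc(O)c(C(c3cc(OC)cc(OC)c3)S(=O)(=O)c3ccc(C)cc3)c(OC)c2)cc1 | intermediate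
33 | 6-[(3,5-dimethoxyphenyl)methylidene]-5-methoxy-3-[(E)-2-(4-methoxyphenyl)ethenyl]cyclohexa-2,4-dien-1-one (not isolated; exocyclic alkene geometry undefined) | COc1ccc(/C=C/C2=CC(=O)C(=Cc3cc(OC)cc(OC)c3)C(OC)=C2)cc1 | intermediate
34 | sulfonium ylide from 23 (not isolated) | CC1CCC2CC1[S+]([CH-]c1ccc(OC)c3c1O[C@@H](c1ccc(OC)cc1OC)[C@@H]3c1cc(OC)cc(OC)c1)C2(C)C | intermediate
35 | (2R,3R)-2-[(2R,3R)-2-(2,4-dimethoxyphenyl)-3-(3,5-dimethoxyphenyl)-4-methoxy-2,3-dihydrobenzofuran-7-yl]-3-(3,5-dimethoxyphenyl)-4-methoxy-6-[(E)-2-(4-methoxyphenyl)ethenyl]-2,3-dihydrobenzofuran | COc1ccc(/C=C/c2cc(OC)c3c(c2)O[C@@H](c2ccc(OC)c4c2O[C@@H](c2ccc(OC)cc2OC)[C@@H]4c2cc(OC)cc(OC)c2)[C@@H]3c2cc(OC)cc(OC)c2)cc1 | intermediate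
36 | (2R,3R)-2-[(2R,3R)-2-(2,4-dihydroxyphenyl)-3-(3,5-dihydroxyphenyl)-4-hydroxy-2,3-dihydrobenzofuran-7-yl]-3-(3,5-dihydroxyphenyl)-6-[(E)-2-(4-hydroxyphenyl)ethenyl]-2,3-dihydrobenzofuran-4-ol | Oc1ccc(/C=C/c2cc(O)c3c(c2)O[C@@H](c2ccc(O)c4c2O[C@@H](c2ccc(O)cc2O)[C@@H]4c2cc(O)cc(O)c2)[C@@H]3c2cc(O)cc(O)c2)cc1 | target

## Step count and least certain steps

Total: 20 steps. Longest linear sequence: 13 steps (1, 2, 3, 4, 5, 7, 9, 10, 11, 12, 13, 19, 20).

**Step 9 (key step).**
- What may go wrong: direct transfer of the alkenyl group from boron to palladium (the Suzuki–Miyaura pathway) may compete with the metallate shift. Alkene binding at palladium may be slow because the β-aryl group is di-ortho-substituted and twisted. Facial selectivity may erode for the same reason.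
- Fallback: exchange the roles of the two aryl groups on C3, so that the hindered ring arrives from palladium and the alkene carries the unhindered one. The fallback sets out from 4 (through aryllithium 5 of step 4) and comes back at 19.
- 5 is quenched with iodine to give 2-iodo-1-methoxy-3-(methoxymethoxy)-4-[(triisopropylsilyloxy)methyl]benzene F1.
- Commercial 1-ethynyl-3,5-dimethoxybenzene is hydroborated as in step 7 to the catechol ester of (E)-2-(3,5-dimethoxyphenyl)ethenylboronic acid F2, which is transesterified with 9 to the B(mac) ester of (E)-2-(3,5-dimethoxyphenyl)ethenylboronic acid F3.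
- Addition of 15 to F3 gives the lithium borate complex F4. This is coupled with F1 under the catalyst of step 9 with NaOTf, which also removes iodide.
- Anti addition across this alkene should give the (1R,2R) boronate F5, the Cα epimer of 17 with the same configuration at Cβ. Oxidation as in step 10 gives the (1R,2R) carbinol F6.
- Because step 11 passes through the Cα cation, F6 should converge on 19.

**Step 19.**
- What may go wrong: poor facial selectivity in the ylide addition, since the stereocentres of ring system A are too remote to help. O-Benzylation of the phenoxide of 32 by the electron-rich sulfonium salt. Self-condensation of the quinone methide. Sommelet–Hauser rearrangement of the ylide.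
- Fallback: build ring system B by enantioselective intramolecular C–H insertion of a diaryl carbene, a known route to 2,3-diaryl-2,3-dihydrobenzofurans. It sets out from 20 and 30 and comes back at 35.
- Mitsunobu etherification of phenol 30 with alcohol 20 (PPh3, DIAD) gives the aryl benzyl ether ketone F7.
- Hydrazine hydrate with acetic acid in hot ethanol gives the hydrazone F8. MnO2 oxidises it to the diaryldiazomethane F9, which is not isolated.
- Rh2(R-PTAD)4 or its antipode inserts the carbene into the benzylic O–CH2 bond. The catalyst fixes C3, and the product is expected as the 2,3-cis dihydrobenzofuran F10.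
- Catalytic TsOH in CH2Cl2 then equilibrates C2 through the benzylic cation to the trans isomer 35.

**Step 11.**
- What may go wrong: solvolysis of the silyl ether at the 2,4-dioxygenated primary benzylic position. E1 loss of a proton from the cation to give a triarylethylene. Incomplete trans selectivity.
- Fallback: replace the cationic closure by an invertive one under neutral conditions. It sets out from 17 and comes back at 19.
- The MOM group of 17 is removed with ZnBr2 and n-PrSH in CH2Cl2 to give the phenol boronate F11.
- H2O2 and NaOH give the (1S,2R) phenol carbinol F12.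
- Mitsunobu cyclodehydration (PPh3, DIAD, THF) closes O1–C2 with inversion at the (S)-carbinol and should give the (2R,3R)-trans ring of 19.

**Step 20.**
- What may go wrong: ionisation of either benzylic C2–O1 bond by the Lewis acid, followed by elimination or ring opening. Addition of HBr to the stilbene. Incomplete cleavage of the hindered ethers.
- Fallback: change from Lewis-acid cleavage to nucleophilic demethylation under basic conditions, where no benzylic cation can form. It sets out from 35 and comes back at 36.
- 35 is heated with NaSEt in DMF at about 130 °C (SN2 attack of thiolate on each methyl group), followed by acidification. No new compound is made (F0).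

## Further compounds

F1 | step 9 | 2-iodo-1-methoxy-3-(methoxymethoxy)-4-[(triisopropylsilyloxy)methyl]benzene | COc1ccc(CO[Si](C(C)C)(C(C)C)C(C)C)c(OCOC)c1I
F2 | step 9 | catechol ester of (E)-2-(3,5-dimethoxyphenyl)ethenylboronic acid | COc1cc(OC)cc(/C=C/B2Oc3ccccc3O2)c1
F3 | step 9 | B(mac) ester of (E)-2-(3,5-dimethoxyphenyl)ethenylboronic acid | COc1cc(OC)cc(/C=C/B2O[C@]3(C)c4cccc5cccc(c45)[C@]3(C)O2)c1
F4 | step 9 | lithium (E)-2-(3,5-dimethoxyphenyl)ethenyl(2,4-dimethoxyphenyl) B(mac) borate | [Li+].COc1cc(OC)cc(/C=C/[B-]2(c3ccc(OC)cc3OC)O[C@]3(C)c4cccc5cccc(c45)[C@]3(C)O2)c1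
F5 | step 9 | B(mac) ester of [(1R,2R)-1-(2,4-dimethoxyphenyl)-2-(3,5-dimethoxyphenyl)-2-{6-methoxy-2-(methoxymethoxy)-3-[(triisopropylsilyloxy)methyl]phenyl}ethyl]boronic acid | COc1ccc(CO[Si](C(C)C)(C(C)C)C(C)C)c(OCOC)c1[C@@H](c1cc(OC)cc(OC)c1)[C@H](c1ccc(OC)cc1OC)B1O[C@]2(C)c3cccc4cccc(c34)[C@]2(C)O1
F6 | step 9 | (1R,2R)-1-(2,4-dimethoxyphenyl)-2-(3,5-dimethoxyphenyl)-2-{6-methoxy-2-(methoxymethoxy)-3-[(triisopropylsilyloxy)methyl]phenyl}ethanol | COc1ccc(CO[Si](C(C)C)(C(C)C)C(C)C)c(OCOC)c1[C@@H](c1cc(OC)cc(OC)c1)[C@H](c1ccc(OC)cc1OC)O
F7 | step 19 | (2-{[(2R,3R)-2-(2,4-dimethoxyphenyl)-3-(3,5-dimethoxyphenyl)-4-methoxy-2,3-dihydrobenzofuran-7-yl]methoxy}-6-methoxy-4-[(E)-2-(4-methoxyphenyl)ethenyl]phenyl)(3,5-dimethoxyphenyl)methanone | COc1ccc(/C=C/c2cc(OC)c(C(=O)c3cc(OC)cc(OC)c3)c(OCc3ccc(OC)c4c3O[C@@H](c3ccc(OC)cc3OC)[C@@H]4c3cc(OC)cc(OC)c3)c2)cc1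
F8 | step 19 | hydrazone of F7 | COc1ccc(/C=C/c2cc(OC)c(C(=NN)c3cc(OC)cc(OC)c3)c(OCc3ccc(OC)c4c3O[C@@H](c3ccc(OC)cc3OC)[C@@H]4c3cc(OC)cc(OC)c3)c2)cc1
F9 | step 19 | diaryldiazomethane from F8 | COc1ccc(/C=C/c2cc(OC)c(C(=[N+]=[N-])c3cc(OC)cc(OC)c3)c(OCc3ccc(OC)c4c3O[C@@H](c3ccc(OC)cc3OC)[C@@H]4c3cc(OC)cc(OC)c3)c2)cc1
F10 | step 19 | (2S,3R)-2-[(2R,3R)-2-(2,4-dimethoxyphenyl)-3-(3,5-dimethoxyphenyl)-4-methoxy-2,3-dihydrobenzofuran-7-yl]-3-(3,5-dimethoxyphenyl)-4-methoxy-6-[(E)-2-(4-methoxyphenyl)ethenyl]-2,3-dihydrobenzofuran (cis at the inner ring) | COc1ccc(/C=C/c2cc(OC)c3c(c2)O[C@H](c2ccc(OC)c4c2O[C@@H](c2ccc(OC)cc2OC)[C@@H]4c2cc(OC)cc(OC)c2)[C@@H]3c2cc(OC)cc(OC)c2)cc1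
F11 | step 11 | B(mac) ester of [(1S,2R)-1-(2,4-dimethoxyphenyl)-2-(3,5-dimethoxyphenyl)-2-{2-hydroxy-6-methoxy-3-[(triisopropylsilyloxy)methyl]phenyl}ethyl]boronic acid | COc1ccc(CO[Si](C(C)C)(C(C)C)C(C)C)c(O)c1[C@@H](c1cc(OC)cc(OC)c1)[C@@H](c1ccc(OC)cc1OC)B1O[C@]2(C)c3cccc4cccc(c34)[C@]2(C)O1
F12 | step 11 | 2-[(1R,2S)-2-(2,4-dimethoxyphenyl)-1-(3,5-dimethoxyphenyl)-2-hydroxyethyl]-3-methoxy-6-[(triisopropylsilyloxy)methyl]phenol | COc1ccc(CO[Si](C(C)C)(C(C)C)C(C)C)c(O)c1[C@@H](c1cc(OC)cc(OC)c1)[C@@H](c1ccc(OC)cc1OC)O
F0 | step 20 | none | none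
A1 | alternative 1 | (2R,3R)-7-bromo-3-(3,5-dimethoxyphenyl)-2-(4-hydroxy-2-methoxyphenyl)-4-methoxy-2,3-dihydrobenzofuran | Brc1ccc(OC)c2c1O[C@@H](c1ccc(O)cc1OC)[C@@H]2c1cc(OC)cc(OC)c1
A2 | alternative 1 | 6-bromo-2-[1-(3,5-dimethoxyphenyl)-2-(4-hydroxy-2-methoxyphenyl)ethenyl]-3-methoxyphenol (achiral; alkene geometry not specified) | Oc1ccc(C=C(c2cc(OC)cc(OC)c2)c2c(OC)ccc(Br)c2O)c(OC)c1
A3 | alternative 2 | nona-O-methyl ether of the target (identical with 35) | COc1ccc(/C=C/c2cc(OC)c3c(c2)O[C@@H](c2ccc(OC)c4c2O[C@@H](c2ccc(OC)cc2OC)[C@@H]4c2cc(OC)cc(OC)c2)[C@@H]3c2cc(OC)cc(OC)c2)cc1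
A4 | alternative 3 | methyl (2R,3R)-6-bromo-2-[(2R,3R)-2-(2,4-dimethoxyphenyl)-3-(3,5-dimethoxyphenyl)-4-methoxy-2,3-dihydrobenzofuran-7-yl]-4-methoxy-2,3-dihydrobenzofuran-3-carboxylate (trans) | Brc1cc(OC)c2c(c1)O[C@@H](c1ccc(OC)c3c1O[C@@H](c1ccc(OC)cc1OC)[C@@H]3c1cc(OC)cc(OC)c1)[C@@H]2C(=O)OC
A5 | alternative 3 | (2R)-7-bromo-2-[(2R,3R)-2-(2,4-dimethoxyphenyl)-3-(3,5-dimethoxyphenyl)-4-methoxy-2,3-dihydrobenzofuran-7-yl]-5-methoxychroman-4-one | Brc1cc(OC)c2c(c1)O[C@@H](c1ccc(OC)c3c1O[C@@H](c1ccc(OC)cc1OC)[C@@H]3c1cc(OC)cc(OC)c1)CC2=O
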